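The data stem from a simulated flask from invented constants; scatter was added.

A small charge of partner, 0.0800 M in south against 0.200 M of the two substrates together, makes partner the limiting reagent. Each partner gives one product, so south can hold at most 40.0% of product. What I need is how that product divides between the hands.

the same everywhere: left-handed substrate 0.10 M; right-handed substrate 0.10 M
- Tuesday's: partner 0.11 M; run made earlier
- Thursday's: partner 1.1 M; run made earlier
- south: partner 0.0800 M; time 12 min
- north: partner 0.250 M; time 12 min
- west: partner 0.800 M; time 12 min

| run | time / min | left-handed product / % | right-handed product / % | left-handed substrate / % |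
|---|---|---|---|---|
| Tuesday's | 0.333 | 8 | 5 | 39 |
| Tuesday's | 1.00 | 18 | 6 | 26 |
| Tuesday's | 1.50 | 22 | 12 | 24 |
| Tuesday's | 2.50 | 25 | 12 | 18 |
| Tuesday's | 4.00 | 27 | 13 | 15 |
| Tuesday's | 5.00 | 28 | 17 | 15 |
| Tuesday's | 6.00 | 30 | 16 | 14 |
| Thursday's | 0.833 | 42 | 43 | 1 |
| Thursday's | 1.50 | 50 | 45 | 0 |
| Thursday's | 2.50 | 52 | 49 | 0 |
| Thursday's | 3.00 | 50 | 48 | 2 |
| Thursday's | 4.00 | 51 | 51 | 2 |
| Thursday's | 5.00 | 54 | 45 | 0 |
| Thursday's | 6.00 | 52 | 46 | 1 |

(readings scatter by 1.5 percentage points)

* excess of left-handed product over right-handed product at the end for south, north, west, in this order
* how the row runs (falls, then rises / hardly changes / falls all the way / rises all the way / rises, then falls)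

- partner is single-handed; left-handed substrate and right-handed substrate are mirror images of each other, charged as a racemate, each of them at the stated concentration
- what may be going on: partner + left-handed substrate -> left-handed product; partner + right-handed substrate -> right-handed product; left-handed substrate <-> achiral form; right-handed substrate <-> achiral form; achiral form -> waste; achiral form -> side product; partner <-> dormant form
- an excess is the difference of the two amounts in percent of their sum
- "hardly changes" means that all values lie within two and a half points (for a concentration: within two and a half percent of the largest)
- the handed part of partner does not stay in what it makes, so the products of the two hands are mirror images too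

Each product forms at a rate constant times [partner] times its own substrate, so [partner] cancels from the ratio of the two rates:

rate to left-handed product / rate to right-handed product = s × [left-handed substrate] / [right-handed substrate]

Here s is the selectivity factor, the ratio of the two rate constants. While the hands stand level, the products form in the ratio s. I read s from Tuesday's rows up to 2.50 min, summing each product:

s = 2.09

excess at level hands = (s − 1)/(s + 1) = 35.2%

The achiral form connects the hands, and I take it to hold them level in south, so my reckoning for south is 35.2%. Thursday's 1.1 M of partner shows the other end: at 6.00 min both products are large and the excess reads 6.12%. I therefore expect the row to fall towards that reading as partner grows.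

The forecast gives 33%, 17% and 6%, a row that falls all the way; for south it argues “partner is limiting, so this is plain resolution at lower conversion”. My figure for south stands higher than the forecast's.

The flasks give 34.8%, 21.6% and 6.91%, a row that falls all the way.

    partner + left-handed substrate → left-handed product (k = 6.87 L mol⁻¹ min⁻¹)
    partner + right-handed substrate → right-handed product (k = 2.93 L mol⁻¹ min⁻¹)
    left-handed substrate ⇌ achiral form (K = 0.850, k = 0.448 min⁻¹)
    right-handed substrate ⇌ achiral form (K = 0.850, k = 0.448 min⁻¹)
    achiral form → waste (k = 0.129 min⁻¹)
    achiral form → side product (k = 0.0425 min⁻¹)
    partner ⇌ dormant form (K = 0.331, k = 0.783 min⁻¹)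

At the start of south, partner uses left-handed substrate 1.2 times as fast as the forward step to achiral form does, while that forward step uses right-handed substrate 1.9 times as fast as partner does. At 1.13 min these figures stand at 0.46 and 5.0. South's hands stand at 11.8% and 12.3% at 12.0 min, with products in the ratio 2.07, a ratio of summed product of the same kind as my reading of s, 2.09. In north at 6.00 min the hands stand at 2.87% and 5.04%, so with the two rate constants above product then forms in the ratio 1.34.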